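**Strategy.** The cyclohexenone is disconnected at C1–C2 (ring numbering: C6 ketone, C1 carrying C7, C2 alkene CH, C3 O‑tigloyl, C4 isopropyl, C5 acetoxy). The key step exploits the C3–C4–C5 stereotriad flanking the C6 ketone. That triad is carried in intact as C2–C4 of a 3‑C‑isopropyl guloside, so a mercury(II)‑triggered Ferrier carbocyclisation turns the pyranose into the carbocycle in one operation, unmasking the C6 ketone and forging C1–C2 by aldol closure. The precursor is a methyl 6‑deoxyhex‑5‑enopyranoside with 2‑O‑PMB, 3‑C‑isopropyl and 4‑O‑acetyl groups, reached from a glucoside through a 3,4‑anhydrogalactoside opened by an isopropyl cuprate.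

Key step: step 10

Remark (assumptions): methyl 4,6‑O‑benzylidene‑α‑D‑glucopyranoside is taken as the purchasable form of methyl α‑D‑glucopyranoside; carbocycle names count from the ketone (ketone = position 1, so target C3/C4/C5 are positions 4/5/6); with C5 trigonal, enol ether 14 is correctly named a β‑L‑lyxo‑hex‑5‑enopyranoside although it derives from the α‑D‑guloside.

**Step 1**
Reactants: 1 methyl 4,6‑O‑[(R)‑benzylidene]‑α‑D‑glucopyranoside
Product: 3 methyl 4,6‑O‑benzylidene‑2‑O‑(4‑methoxybenzyl)‑α‑D‑glucopyranoside, via stannylene acetal 2 (not isolated)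
Conditions: Bu2SnO, toluene, reflux (Dean–Stark); then PMBCl, Bu4NI (cat.), 90 °C
Reagents that add atoms: 4‑methoxybenzyl chloride COc1ccc(CCl)cc1; dibutyltin oxide CCCC[Sn](=O)CCCC (its atoms stay only in 2)
Why: Stannylene‑acetal‑mediated regioselective Williamson etherification, in which the O2 oxygen of an α‑glucoside (cis to the anomeric methoxy group) is the more nucleophilic tin alkoxide, so the PMB ether should form mainly at O2 without touching any stereocentre.

**Step 2**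
Reactants: 3 methyl 4,6‑O‑benzylidene‑2‑O‑(4‑methoxybenzyl)‑α‑D‑glucopyranoside
Product: 4 methyl 2‑O‑(4‑methoxybenzyl)‑α‑D‑glucopyranoside
Conditions: AcOH/H2O (4:1), 60 °C
Reagents that add atoms: none
Why: Acid‑catalysed acetal hydrolysis removes the benzylidene group, while the PMB ether and the methyl glycoside are stable to warm aqueous acetic acid.

**Step 3**
Reactants: 4 methyl 2‑O‑(4‑methoxybenzyl)‑α‑D‑glucopyranoside
Product: 5 methyl 3,6‑di‑O‑benzoyl‑2‑O‑(4‑methoxybenzyl)‑α‑D‑glucopyranoside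
Conditions: BzCl (2.1 equiv), pyridine/CH2Cl2, −40 → −20 °C
Reagents that add atoms: benzoyl chloride O=C(Cl)c1ccccc1
Why: Kinetically controlled selective acylation, in which the primary O6 reacts first and O3 next while O4 is the least reactive hydroxyl of α‑glucopyranosides (the order that leaves O4 free in their partial benzoylation), so O4 alone should remain for activation.

**Step 4**
Reactants: 5 methyl 3,6‑di‑O‑benzoyl‑2‑O‑(4‑methoxybenzyl)‑α‑D‑glucopyranoside
Product: 6 methyl 3,6‑di‑O‑benzoyl‑4‑O‑methanesulfonyl‑2‑O‑(4‑methoxybenzyl)‑α‑D‑glucopyranoside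
Conditions: MsCl, Et3N, DMAP (cat.), CH2Cl2, 0 °C → rt
Reagents that add atoms: methanesulfonyl chloride CS(=O)(=O)Cl
Why: Sulfonylation of the one remaining secondary alcohol turns O4 into a leaving group with retention at C4.

**Step 5**
Reactants: 6 methyl 3,6‑di‑O‑benzoyl‑4‑O‑methanesulfonyl‑2‑O‑(4‑methoxybenzyl)‑α‑D‑glucopyranoside
Product: 8 methyl 3,4‑anhydro‑2‑O‑(4‑methoxybenzyl)‑α‑D‑galactopyranoside, via diol mesylate 7 (not isolated)
Conditions: NaOMe (3 equiv), MeOH/CH2Cl2, 0 °C → rt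
Reagents that add atoms: none
Why: Zemplén transesterification frees O3 and O6, and the O3 alkoxide then displaces the trans C4 mesylate by intramolecular SN2 (3‑exo‑tet epoxide closure), inverting C4 to the galacto epoxide; with O2 etherified no epoxide migration is possible, and O6 cannot reach the rear side of C3 or C4.

**Step 6**
Reactants: 8 methyl 3,4‑anhydro‑2‑O‑(4‑methoxybenzyl)‑α‑D‑galactopyranoside; 9 isopropylmagnesium chloride
Product: 10 methyl 3‑deoxy‑3‑C‑isopropyl‑2‑O‑(4‑methoxybenzyl)‑α‑D‑gulopyranoside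
Conditions: i‑PrMgCl (4 equiv), CuI (0.2 equiv), THF, −40 → −10 °C; aq NH4Cl
Reagents that add atoms: isopropylmagnesium chloride (9) CC(C)[Mg]Cl
Why: Copper‑catalysed Grignard opening of an epoxide (SN2, anti), in which trans‑diaxial (Fürst–Plattner) attack on the half‑chair with C6 pseudo‑equatorial and the anomeric methoxy pseudo‑axial should deliver isopropyl to C3 from the face opposite the epoxide oxygen, inverting C3 and leaving O4 on the upper face to set the gulo array (isopropyl cis to O2, trans to O4); the 6‑OH is carried as its magnesium alkoxide, hence the excess reagent.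

**Step 7**
Reactants: 10 methyl 3‑deoxy‑3‑C‑isopropyl‑2‑O‑(4‑methoxybenzyl)‑α‑D‑gulopyranoside
Product: 11 methyl 3,6‑dideoxy‑6‑iodo‑3‑C‑isopropyl‑2‑O‑(4‑methoxybenzyl)‑α‑D‑gulopyranoside
Conditions: I2, PPh3, imidazole, THF, 0 °C → rt
Reagents that add atoms: iodine II
Why: Garegg–Samuelsson (Appel‑type) iodination, in which the alkoxyphosphonium ion forms and is displaced by iodide far faster at the primary C6 than at the hindered secondary O4, so the 4‑OH should survive.

**Step 8**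
Reactants: 11 methyl 3,6‑dideoxy‑6‑iodo‑3‑C‑isopropyl‑2‑O‑(4‑methoxybenzyl)‑α‑D‑gulopyranoside; 12 acetic anhydride
Product: 13 methyl 4‑O‑acetyl‑3,6‑dideoxy‑6‑iodo‑3‑C‑isopropyl‑2‑O‑(4‑methoxybenzyl)‑α‑D‑gulopyranoside
Conditions: Ac2O, pyridine, DMAP (cat.), CH2Cl2, rt
Reagents that add atoms: acetic anhydride (12) CC(=O)OC(C)=O
Why: DMAP‑catalysed acylation of the remaining secondary alcohol with retention at C4 installs the acetate of the target.

**Step 9**
Reactants: 13 methyl 4‑O‑acetyl‑3,6‑dideoxy‑6‑iodo‑3‑C‑isopropyl‑2‑O‑(4‑methoxybenzyl)‑α‑D‑gulopyranoside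
Product: 14 methyl 4‑O‑acetyl‑3,6‑dideoxy‑3‑C‑isopropyl‑2‑O‑(4‑methoxybenzyl)‑β‑L‑lyxo‑hex‑5‑enopyranoside (the 5,6‑ene of guloside 13)
Conditions: AgF, pyridine, rt, dark
Reagents that add atoms: none
Why: Silver‑assisted dehydrohalogenation (E2‑type) of the primary iodide toward H5 is the classical entry to 6‑deoxyhex‑5‑enopyranosides and leaves acetate and PMB groups intact; C5 ceases to be a stereocentre.

**Step 10**
Reactants: 14 methyl 4‑O‑acetyl‑3,6‑dideoxy‑3‑C‑isopropyl‑2‑O‑(4‑methoxybenzyl)‑β‑L‑lyxo‑hex‑5‑enopyranoside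
Product: 16 (2R,3S,4R,5R)‑2‑acetoxy‑5‑hydroxy‑3‑isopropyl‑4‑[(4‑methoxybenzyl)oxy]cyclohexan‑1‑one, via mercurio keto aldehyde 15 (not isolated)
Conditions: Hg(OCOCF3)2 (5 mol %), acetone/H2O (4:1), rt
Reagents that add atoms: water O; mercury(II) trifluoroacetate O=C(O[Hg]OC(=O)C(F)(F)F)C(F)(F)F (its atoms stay only in 15)
Why: Hg(II) adds to the electron‑rich exocyclic enol ether of 14 with water entering at C5, the hemiketal collapses with loss of methanol to the 1,5‑dicarbonyl compound 15 (sugar C1 an aldehyde, C6 an α‑mercurio ketone), and this latent enolate adds to the aldehyde to form the C6–C1 bond (target C1–C2) while releasing Hg(II) for turnover. The closest known reaction type is the Ferrier carbocyclisation of 6‑deoxyhex‑5‑enopyranosides to β‑hydroxycyclohexanones, which tolerates esters and benzyl‑type ethers. The six‑membered carbocycle closes in a 6‑(enolendo)‑exo‑trig aldol mode. The one new stereocentre, the carbinol carbon, is governed by the chair‑like aldol transition state and is expected to place the hydroxyl trans to the substituent on former sugar C3 (here isopropyl), but either epimer is acceptable because step 11 removes this centre. The selectivity needed is that enolate character arises only at former C6 and never at the acetoxy‑bearing α′‑carbon, which the site‑specific C–Hg bond secures, while the near‑neutral aqueous medium leaves the acetate, the PMB ether and the three inherited stereocentres untouched.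

**Step 11**
Reactants: 16 (2R,3S,4R,5R)‑2‑acetoxy‑5‑hydroxy‑3‑isopropyl‑4‑[(4‑methoxybenzyl)oxy]cyclohexan‑1‑one
Product: 18 (4S,5S,6R)‑6‑acetoxy‑5‑isopropyl‑4‑[(4‑methoxybenzyl)oxy]cyclohex‑2‑en‑1‑one, via β‑mesyloxy ketone 17 (not isolated)
Conditions: MsCl, Et3N, CH2Cl2, 0 °C → rt
Reagents that add atoms: methanesulfonyl chloride CS(=O)(=O)Cl (its atoms stay only in 17)
Why: Mesylation of the β‑hydroxy ketone followed by E1cB elimination toward the acidic ring methylene gives the conjugated enone and erases the carbinol centre; the acetoxy‑bearing α′‑carbon has no β‑leaving group and sits in its stable arrangement trans to isopropyl.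

**Step 12**
Reactants: 18 (4S,5S,6R)‑6‑acetoxy‑5‑isopropyl‑4‑[(4‑methoxybenzyl)oxy]cyclohex‑2‑en‑1‑one; 19 formaldehyde
Product: 20 (4S,5S,6R)‑6‑acetoxy‑2‑(hydroxymethyl)‑5‑isopropyl‑4‑[(4‑methoxybenzyl)oxy]cyclohex‑2‑en‑1‑one
Conditions: 37% aq HCHO, DMAP (0.2 equiv), THF, rt
Reagents that add atoms: formaldehyde (19) C=O
Why: Morita–Baylis–Hillman hydroxymethylation, in which DMAP adds reversibly to the enone β‑carbon, the enolate is trapped by formaldehyde at the α‑carbon (target C1) and loss of DMAP regenerates the enone now bearing C7; no stereocentre is formed.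

**Step 13**
Reactants: 20 (4S,5S,6R)‑6‑acetoxy‑2‑(hydroxymethyl)‑5‑isopropyl‑4‑[(4‑methoxybenzyl)oxy]cyclohex‑2‑en‑1‑one
Product: 21 (4S,5S,6R)‑6‑acetoxy‑4‑hydroxy‑2‑(hydroxymethyl)‑5‑isopropylcyclohex‑2‑en‑1‑one
Conditions: DDQ, CH2Cl2/pH 7 buffer (10:1), 0 °C → rt
Reagents that add atoms: none
Why: Oxidative PMB ether cleavage with DDQ (hydride abstraction to the oxocarbenium ion, then hydrolysis) under buffered conditions should spare the enone, the acetate and the electron‑poor allylic alcohol.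

**Step 14**
Reactants: 21 (4S,5S,6R)‑6‑acetoxy‑4‑hydroxy‑2‑(hydroxymethyl)‑5‑isopropylcyclohex‑2‑en‑1‑one; 22 tiglic acid
Product: 23 (4S,5S,6R)‑6‑acetoxy‑5‑isopropyl‑4‑(tigloyloxy)‑2‑[(tigloyloxy)methyl]cyclohex‑2‑en‑1‑one (target CNP0218511.1)
Conditions: tiglic acid (3 equiv), 2,4,6‑Cl3C6H2COCl, Et3N, toluene, rt; then 21, DMAP, rt → 40 °C
Reagents that add atoms: tiglic acid (22) C/C=C(\C)C(O)=O
Why: Yamaguchi esterification, in which the DMAP‑activated mixed anhydride of tiglic acid acylates both the primary C7 hydroxyl and the hindered allylic ring hydroxyl in one operation; the (E)‑tiglate is the stable geometry and no stereocentre is touched.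

**Compound list**
1 | methyl 4,6‑O‑[(R)‑benzylidene]‑α‑D‑glucopyranoside | CO[C@@H]1[C@H](O)[C@@H](O)[C@@H]2O[C@H](c3ccccc3)OC[C@H]2O1 | starting material
2 | methyl 4,6‑O‑benzylidene‑2,3‑O‑(dibutylstannanediyl)‑α‑D‑glucopyranoside (stannylene acetal) | CO[C@@H]1[C@@H]2O[Sn](CCCC)(CCCC)O[C@H]2[C@@H]3O[C@H](c4ccccc4)OC[C@H]3O1 | intermediate (not isolated)
3 | methyl 4,6‑O‑benzylidene‑2‑O‑(4‑methoxybenzyl)‑α‑D‑glucopyranoside | CO[C@@H]1[C@H](OCc2ccc(OC)cc2)[C@@H](O)[C@@H]2O[C@H](c3ccccc3)OC[C@H]2O1 | intermediate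
4 | methyl 2‑O‑(4‑methoxybenzyl)‑α‑D‑glucopyranoside | CO[C@@H]1[C@H](OCc2ccc(OC)cc2)[C@@H](O)[C@H](O)[C@@H](CO)O1 | intermediate
5 | methyl 3,6‑di‑O‑benzoyl‑2‑O‑(4‑methoxybenzyl)‑α‑D‑glucopyranoside | CO[C@@H]1[C@H](OCc2ccc(OC)cc2)[C@@H](OC(=O)c2ccccc2)[C@H](O)[C@@H](COC(=O)c2ccccc2)O1 | intermediate
6 | methyl 3,6‑di‑O‑benzoyl‑4‑O‑methanesulfonyl‑2‑O‑(4‑methoxybenzyl)‑α‑D‑glucopyranoside | CO[C@@H]1[C@H](OCc2ccc(OC)cc2)[C@@H](OC(=O)c2ccccc2)[C@H](OS(C)(=O)=O)[C@@H](COC(=O)c2ccccc2)O1 | intermediate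
7 | methyl 4‑O‑methanesulfonyl‑2‑O‑(4‑methoxybenzyl)‑α‑D‑glucopyranoside | CO[C@@H]1[C@H](OCc2ccc(OC)cc2)[C@@H](O)[C@H](OS(C)(=O)=O)[C@@H](CO)O1 | intermediate (not isolated)
8 | methyl 3,4‑anhydro‑2‑O‑(4‑methoxybenzyl)‑α‑D‑galactopyranoside | CO[C@@H]1[C@H](OCc2ccc(OC)cc2)[C@H]2O[C@H]2[C@@H](CO)O1 | intermediate
9 | isopropylmagnesium chloride | CC(C)[Mg]Cl | starting material
10 | methyl 3‑deoxy‑3‑C‑isopropyl‑2‑O‑(4‑methoxybenzyl)‑α‑D‑gulopyranoside | CO[C@@H]1[C@H](OCc2ccc(OC)cc2)[C@H](C(C)C)[C@@H](O)[C@@H](CO)O1 | intermediate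
11 | methyl 3,6‑dideoxy‑6‑iodo‑3‑C‑isopropyl‑2‑O‑(4‑methoxybenzyl)‑α‑D‑gulopyranoside | CO[C@@H]1[C@H](OCc2ccc(OC)cc2)[C@H](C(C)C)[C@@H](O)[C@@H](CI)O1 | intermediate
12 | acetic anhydride | CC(=O)OC(C)=O | starting material
13 | methyl 4‑O‑acetyl‑3,6‑dideoxy‑6‑iodo‑3‑C‑isopropyl‑2‑O‑(4‑methoxybenzyl)‑α‑D‑gulopyranoside | CO[C@@H]1[C@H](OCc2ccc(OC)cc2)[C@H](C(C)C)[C@@H](OC(C)=O)[C@@H](CI)O1 | intermediate
14 | methyl 4‑O‑acetyl‑3,6‑dideoxy‑3‑C‑isopropyl‑2‑O‑(4‑methoxybenzyl)‑β‑L‑lyxo‑hex‑5‑enopyranoside | CO[C@@H]1[C@H](OCc2ccc(OC)cc2)[C@H](C(C)C)[C@@H](OC(C)=O)C(=C)O1 | intermediate (key‑step precursor)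
15 | aldehydo‑4‑O‑acetyl‑3,6‑dideoxy‑3‑C‑isopropyl‑2‑O‑(4‑methoxybenzyl)‑6‑(trifluoroacetoxymercurio)‑L‑lyxo‑hexos‑5‑ulose | O=C[C@H](OCc1ccc(OC)cc1)[C@H](C(C)C)[C@@H](OC(C)=O)C(=O)C[Hg]OC(=O)C(F)(F)F | intermediate (not isolated)
16 | (2R,3S,4R,5R)‑2‑acetoxy‑5‑hydroxy‑3‑isopropyl‑4‑[(4‑methoxybenzyl)oxy]cyclohexan‑1‑one (OAc trans, OPMB cis, OH trans to isopropyl) | C1[C@@H](O)[C@H](OCc2ccc(OC)cc2)[C@H](C(C)C)[C@@H](OC(C)=O)C1=O | intermediate (key‑step product)
17 | 5‑O‑methanesulfonate of 16 | C1[C@@H](OS(C)(=O)=O)[C@H](OCc2ccc(OC)cc2)[C@H](C(C)C)[C@@H](OC(C)=O)C1=O | intermediate (not isolated)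
18 | (4S,5S,6R)‑6‑acetoxy‑5‑isopropyl‑4‑[(4‑methoxybenzyl)oxy]cyclohex‑2‑en‑1‑one | C1=C[C@H](OCc2ccc(OC)cc2)[C@H](C(C)C)[C@@H](OC(C)=O)C1=O | intermediate
19 | formaldehyde | C=O | starting material
20 | (4S,5S,6R)‑6‑acetoxy‑2‑(hydroxymethyl)‑5‑isopropyl‑4‑[(4‑methoxybenzyl)oxy]cyclohex‑2‑en‑1‑one | OCC1=C[C@H](OCc2ccc(OC)cc2)[C@H](C(C)C)[C@@H](OC(C)=O)C1=O | intermediate
21 | (4S,5S,6R)‑6‑acetoxy‑4‑hydroxy‑2‑(hydroxymethyl)‑5‑isopropylcyclohex‑2‑en‑1‑one | OCC1=C[C@H](O)[C@H](C(C)C)[C@@H](OC(C)=O)C1=O | intermediate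
22 | tiglic acid, (E)‑2‑methylbut‑2‑enoic acid | C/C=C(\C)C(O)=O | starting material
23 | (4S,5S,6R)‑6‑acetoxy‑5‑isopropyl‑4‑(tigloyloxy)‑2‑[(tigloyloxy)methyl]cyclohex‑2‑en‑1‑one | C/C=C(\C)C(=O)OCC1=C[C@H](OC(=O)/C(C)=C/C)[C@H](C(C)C)[C@@H](OC(C)=O)C1=O | target

**Total step count:** 14. **Longest linear sequence:** 14 steps (1 → 23).

**Steps most likely to fail**

1. Step 6. Carbon transfer from a secondary, β‑hydride‑bearing Grignard reagent may be outrun by chloride opening of the epoxide or by hydride delivery, and attack may stray to C4. Setting out from 8, the epoxide would instead be opened with isopropenylmagnesium bromide and catalytic CuI in THF at −30 °C, an sp2 donor that cannot transfer hydride and is less hindered, to give methyl 3‑deoxy‑3‑C‑isopropenyl‑2‑O‑(4‑methoxybenzyl)‑α‑D‑gulopyranoside F1. Homogeneous hydrogenation of its 1,1‑disubstituted alkene (H2, RhCl(PPh3)3, benzene/EtOH), which leaves the PMB ether alone, would rejoin the route at 10.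

2. Step 12. Conjugate addition of the amine catalyst to the hindered β‑carbon may be slow, so that hydrolysis or transfer of the α′‑acetate, or epimerisation at its carbon, intervenes in the aqueous basic medium. Setting out from 18, anhydrous α‑iodination (I2, pyridine, CH2Cl2, 0 °C) should give (4R,5S,6R)‑6‑acetoxy‑2‑iodo‑5‑isopropyl‑4‑[(4‑methoxybenzyl)oxy]cyclohex‑2‑en‑1‑one F2 (same spatial arrangement as 18; only the C4 descriptor changes). Stille coupling with (tributylstannyl)methanol (Pd2(dba)3, AsPh3, CuI, NMP, 50 °C) would then install C7 and rejoin the route at 20.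

3. Step 3. Discrimination between O3 and O4 may be incomplete, so that benzoate ends up on O4 or on all three oxygens. Setting out from 3, the only free hydroxyl (O3) would be benzoylated (BzCl, pyridine, DMAP) to methyl 3‑O‑benzoyl‑4,6‑O‑benzylidene‑2‑O‑(4‑methoxybenzyl)‑α‑D‑glucopyranoside F3. The acetal would be hydrolysed as in step 2 to methyl 3‑O‑benzoyl‑2‑O‑(4‑methoxybenzyl)‑α‑D‑glucopyranoside F4, and the primary O6 alone benzoylated (BzCl 1.05 equiv, pyridine, −40 °C) to rejoin the route at 5. Each acylation then relies only on blocking or on primary‑versus‑secondary discrimination.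

**Further compounds**
F1 | step 6 | methyl 3‑deoxy‑3‑C‑isopropenyl‑2‑O‑(4‑methoxybenzyl)‑α‑D‑gulopyranoside | CO[C@@H]1[C@H](OCc2ccc(OC)cc2)[C@H](C(C)=C)[C@@H](O)[C@@H](CO)O1
F2 | step 12 | (4R,5S,6R)‑6‑acetoxy‑2‑iodo‑5‑isopropyl‑4‑[(4‑methoxybenzyl)oxy]cyclohex‑2‑en‑1‑one | IC1=C[C@H](OCc2ccc(OC)cc2)[C@H](C(C)C)[C@@H](OC(C)=O)C1=O
F3 | step 3 | methyl 3‑O‑benzoyl‑4,6‑O‑benzylidene‑2‑O‑(4‑methoxybenzyl)‑α‑D‑glucopyranoside | CO[C@@H]1[C@H](OCc2ccc(OC)cc2)[C@@H](OC(=O)c2ccccc2)[C@@H]2O[C@H](c3ccccc3)OC[C@H]2O1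
F4 | step 3 | methyl 3‑O‑benzoyl‑2‑O‑(4‑methoxybenzyl)‑α‑D‑glucopyranoside | CO[C@@H]1[C@H](OCc2ccc(OC)cc2)[C@@H](OC(=O)c2ccccc2)[C@H](O)[C@@H](CO)O1
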